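- The vessel is closed, stirred and isothermal; it holds substrate and catalyst, the readings follow substrate and target, and the two isomers go unread. Amounts are fractions of the charge.

all flasks: substrate 0.020 M; catalyst 0.5 mol%
- ash: the very flask that is asked about, followed so far
- flask: time 1.5 h

ash run (percent of the substrate charged)

| time / min | substrate / % | target / % |
|---|---|---|
| 0.833 | 50 | 37 |
| 2.00 | 35 | 29 |
| 5.00 | 24 | 27 |
| 10.0 | 26 | 24 |

(readings scatter by 2 percentage points)

- the reaction counts as stopped when no species that holds the substrate changes by six tenths of a point or more over the second half of the time

- the state of affairs at 1.5 h: stopped, and by what, or still going (forward and back rates have come level / all of the substrate has reacted / no working catalyst is left / it is still moving)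
- conversion of substrate at 1.5 h
- amount of target at 1.5 h, in percent of the substrate charged
- amount of isomer of the product B at 1.5 h, in percent of the substrate charged
- amount of isomer of the product A at 1.5 h, in percent of the substrate charged
- amount of target if the flask were left three thousand times as long, in percent of the substrate charged

- First rung, the fastest: by 0.833 min of the ash run the substrate reads 50%, so half of the charge has moved, and the target reads 37%, higher than at any later reading.
- Second rung: up to 5.00 min of the ash run substrate and target fall to readings of 24% and 27%, so the unread isomers, taken together by difference, grow from 13.0% to 49.0%.
- Third rung: from 5.00 min to 10.0 min of the ash run the target reading moves by 3 percentage points and the substrate reading by 2 points, while a difference of two readings scatters by 2.8 points. The correction to a standing flask is thus of the size of that scatter.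
- The plateau share, the mean of a species' last two readings once they differ by no more than about their scatter, is for the target of the ash run 25.5%, uncertain by 1.4 points.
- The asked time is 9.00 times 10.0 min, so this reckoning carries the plateau forward unchanged: target 25.5%, and conversion 75.0%. The readings do not separate level rates from a dead catalyst, and they do not show how the isomers divide; the reckoning takes level rates, which keeps the target at 25.5% for the long wait too.
- The forecast says forward and back rates have come level, with conversion 75%, target 25%, isomer of the product B 25%, isomer of the product A 25% and 25% of target after the long wait; the overshoot and relaxation, in its words, “fit a reversible network somewhat better, so I choose equilibrium”.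

    substrate ⇌ target (K = 0.920, k = 0.0189 /s)
    target ⇌ isomer of the product A (K = 0.900, k = 0.00297 /s)
    isomer of the product A + catalyst ⇌ substrate + catalyst, rate k3*[catalyst]*[isomer of the product A] forward; the back reaction follows from the equilibrium constant (k = 62.2 /M/s)
    catalyst ⇌ dormant form (K = 0.670, k = 0.0413 /s)
    target ⇌ isomer of the product B (K = 0.974, k = 0.00596 /s)

- In the flask, forward and back rates have come level, with conversion 72.6%, target 25.2%, isomer of the product B 24.6%, isomer of the product A 22.7% and 25.2% of target after the long wait. This is an equilibrium, and at 1.50 h it stands with catalyst at 59.9% and dormant form at 40.1% of the catalyst charged. The plateau share 25.5% is a reading to carry through the flask's standing state: the target stands at 25.3% after 0.150 h and at 25.2% after 15.0 h. The neighbour, charged with 0.0050 M, a quarter of the substrate at the same loading, is reckoned at the same 25.5% and gives 25.2% of target at 1.50 h.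

Readings and results come from a simulation from invented constants, and the scatter is random.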